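(The numbers of this flask are those of an exercise.)

Z.E cannot stay for good in a flask in which it turns into X: its amount has to rise, peak and fall, so I ask where each reading stands against the peak.

    Z + E → Z.E, rate k1*[Z]*[E]^0.5 (k1 = 8.6 /M^0.5/h, Ea1 = 76.0 kJ/mol)
    D ⇌ Z.E, rate k2*(cs2 - [Z.E]) while solid is left; crystals form when [Z.E] > cs2 (cs2 = 0.10 M, k2 = 63 /h)
    G ⇌ E, rate k3*(csat - [E]) (k3 = 14 /h, csat = 9.3 mM)
    Z.E → X (k4 = 0.20 /h, Ea4 = 105 kJ/mol)
    (constants at 25 °C)

the same everywhere: Z 0.13 M; G 9.3 mM (held); time 6.0 h
- beta: temperature −5 °C
- delta: temperature 25 °C

- amounts and yields of Z.E count D too
- given per volume of solution although it is solid: D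
- at the start none of E is dissolved
- at 25 °C the constants are as listed, elsewhere as the activation energies make them

1. the best flask by amount of Z.E, in percent of the Z charged; "all alike" if 1.5 percentage points covers them all (beta / delta / all alike)
2. amount of Z.E at the end, in percent of the Z charged, beta
3. amount of Z.E at the end, in percent of the Z charged, delta

I order the clocks, fastest first. The gas crosses over in about 0.0714 h, which is faster than Z is consumed. So E follows its steady value, and for that value I take its ceiling, 9.3 mM. That overstates the early rate in delta, where E starts from zero and the first step at this cE would take 0.108 M/h against a largest supply of 0.130 M/h.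

Z then falls pseudo-first-order with a constant a, the rate constant of the first step times the root of cE. This gives 0.829 /h in delta and 0.0269 /h in beta. Z.E is lost with a constant b, 0.20 /h in delta and 0.00175 /h in beta.

My zero is the symmetric case a = b, where the peak stands at one over a. Away from it, the peak lies at ln(a/b)/(a−b). In delta that is 2.26 h, and this peak time, the moment at which making equals loss, is what I carry. In beta it is 109 h. So delta is read past its peak, and beta long before its peak.

My estimate of the peak height in delta is the charged cZ times exp(−b·tpeak), or 0.0827 M. This is less than the solubility, so I expect no D. The two-stage formula a/(a−b)·(exp(−bt)−exp(−at)) gives me 14.8 % for beta and 38.8 % for delta.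

The forecast names delta, with 14.5 % for beta and 41.5 % for delta. Its delta value stands above mine. On crystals we agree: “no crystals form and all of it decays”.

The simulation gives delta, with 14.5 % for beta and 41.2 % for delta.

In delta at 1.11 h, the half-life of Z by the first step is 1.0 h, shorter than the 3.5 h of dissolved Z.E by the step to X, and dissolved Z.E is made 3.99 times faster than it is used up. At 6.00 h that ratio is 0.113, and my peak time of 2.26 h lies between these two moments.

Now take delta read at 4.0 h. The peak time is still 2.26 h, but the reading stands nearer to it, and the formula gives 54.4 %. The simulation gives 56.0 %.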